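(The numbers were drawn at random within sensible limits; the run is a simulation.)

Late in each run the share asked for is the sum of how the intermediate was divided between the two nucleophiles along the way.

    second nucleophile + intermediate → other capture product (k1 = 9.3 M⁻¹ s⁻¹)
    first nucleophile + intermediate → target (k2 = 41 M⁻¹ s⁻¹)
    starting material ⇌ intermediate (K3 = 0.087, k3 = 0.029 s⁻¹)
    starting material + protic impurity → quenched substrate (k4 = 2.8 M⁻¹ s⁻¹)

| flask | starting material | first nucleophile | second nucleophile | protic impurity | time | remark |
|---|---|---|---|---|---|---|
| maple | 0.050 M | 0.0600 M | 0.0900 M | 0.0150 M | 2.0 min | a tube with plug flow, the mixed feed as stated, residence time 2.0 min |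
| oak | 0.050 M | 0.0600 M | 0.0900 M (fed, over 2.00 min) | 0.0150 M | 2.0 min | all but second nucleophile at the start; second nucleophile goes in evenly over 2.00 min, the run ends at 2.0 min |
| ash | 0.050 M | 0.0600 M | 0.0900 M | 0.0150 M | 2.0 min | a closed flask charged with all of it at once and left for 2.0 min |
| birch | 0.050 M | 0.0600 M | 0.0900 M | 0.0150 M |  | a single well-mixed tank run continuously and read at steady state, 2.0 min in it on average |

- the set-up with the highest share of target in all that became target or other capture product, at the outlet or at the end ("none" if the first two lie within 2 percentage points) (maple / oak / ash / birch / none)
- share of target in all that became target or other capture product, at the outlet or at the end, maple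
- share of target in all that became target or other capture product, at the outlet or at the end, oak
- share of target in all that became target or other capture product, at the outlet or at the end, ash
- share of target in all that became target or other capture product, at the outlet or at the end, birch

- the stated concentrations are those of everything mixed, before any reaction; amounts are the same in each set-up
- the feed brings no volume worth counting
- run time (maple): 2.0 min

Our carried quantity is the capture ratio 2.94, a selectivity factor: k2[first nucleophile] over k1[second nucleophile], taken at the concentrations the intermediate meets, here the charged ones. Its share of target is ratio/(1 + ratio). That holds because the intermediate, with both captures at charge, has a half-life of 0.210 s, far shorter than the 0.40 min of starting material by its forward step, so it is captured as it forms.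

For ash, we let the impurity take its whole charge, because its own half-life with starting material at charge is 4.95 s, shorter than that 0.40 min. That leaves 0.0350 M for the products. The charged ratio gives 74.6%.

We put that back for a second round. The mean concentrations become 0.0469 M of first nucleophile and 0.0856 M of second, so the ratio is 2.42 and the share 70.8%. Maple runs the same history along its tube.

In oak the second nucleophile arrives evenly. We take the forward time constant of starting material, 0.575 min, shorter than the feed, as the typical moment of formation, and there the dose fraction is 0.287. The ratio is then 10.2 and the share 91.1%. A second round, with 0.0441 M of first nucleophile, gives 7.51 and 88.2%.

Turn the question round. For oak to fall within 2 percentage points of ash, its ratio must come down close to the 2.42 we reckoned for ash. Our ratio for oak stands at 7.51, higher by a factor of 3.10.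

The forecast gives 71% for maple, 88% for oak, 71% for ash and 68.7% for birch, with oak best: “Feeding the second nucleophile slowly keeps it scarce during the early period when most of the intermediate is formed”.

The simulation gives 70.9%, 89.0%, 70.9% and 68.6% in that order, with oak best.

For the neighbour of oak charged with 0.24 M of first nucleophile, the same dose fraction gives a ratio of 37.9, a share of 97.4%, and that flask gives 97.9%. Oak itself still holds 3.00% of its starting material at 2.00 min. Its end amounts give a running ratio of 1.53, lower than our 7.51, a running share of 60.5%. At 20.0 min oak's starting material is 0%, its target has gone from 60.2% to 62.0%, its other capture product from 7.43% to 8.60%, and its share from 89.0% to 87.8%.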